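Numbering runs from C1 (lactone carbonyl) to C12 (methyl). The caffeoyloxy carbon C11 is bonded directly to C10 of the tetrahydrofuran ring (O7, C7–C10). The ester carbonyl carbon can therefore span O10 and O11 in a 1,3-dioxolan-2-ylium ring, and O7 can displace the C10–O bond of that ring.
Retrosynthetic cuts, in order: the phenol and O6 protecting groups; O7–C10 together with the acyl C–O bonds (7,10,11-triol plus caffeic orthoester); C2=C3 and O5–C1 (metathesis, acrylate); C4–C5 (allylboration); C6–C7 (γ-alkoxyallylboration).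
Forward: the C7–C12 aldehyde from L-rhamnal, then C6–C7, then C4–C5, then the dihydropyranone ring by ring-closing metathesis. The tetrahydrofuran ring closes last, in the same operation that installs the caffeate.
Stereochemistry: C10 and C11 come from L-rhamnose (C11 kept, C10 inverted on ring closure). C6 and C7 come from a (+)-α-pinene-derived (Z)-alkoxyallylborane, and C5 from the (−)-α-pinene-derived allylborane.

Key step: step 16

Remark: the descriptor at C6 switches between R and S along the route only because the CIP ranks of its neighbours change with the O-substituents; no bond at C6 is made or broken after step 6.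

Step 1
Reactants: 1 3,4-di-O-acetyl-L-rhamnal
Product: 2 (2E,4R,5S)-4-acetoxy-5-hydroxyhex-2-enal
Conditions: HgSO4 (2 mol %), 5 mM aq H2SO4, 1,4-dioxane, rt
Reagents that add atoms: water, O
Why: Perlin hydrolysis, in which HgSO4-catalysed hydration of the enol ether, ring opening and loss of the allylic C3 acetate should give the E-enal while the two carbinol carbons that become C10 and C11 stay untouched.

Step 2
Reactants: 2 (2E,4R,5S)-4-acetoxy-5-hydroxyhex-2-enal
Product: 3 4-O-acetyl-2,3,6-trideoxy-L-erythro-hexopyranose (4-O-acetyl-L-amicetose; anomeric mixture)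
Conditions: H2 (1 atm), 10% Pd/C, EtOAc, rt
Reagents that add atoms: none
Why: Heterogeneous hydrogenation at balloon pressure should saturate only the conjugated C=C, and the released 5-hydroxy aldehyde rests as its pyranose lactol with both stereocentres unchanged.

Step 3
Reactants: 3 4-O-acetyl-2,3,6-trideoxy-L-erythro-hexopyranose
Product: 4 (4R,5S)-hexane-1,4,5-triol
Conditions: LiAlH4, THF, 0 °C → rt; H2O/aq NaOH work-up
Reagents that add atoms: none
Why: Hydride reduction of the lactol (through its ring-opened carbonyl form) and reductive cleavage of the acetate should deliver the free erythro triol in one operation.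

Step 4
Reactants: 4 (4R,5S)-hexane-1,4,5-triol
Product: 5 3-[(4R,5S)-2,2,5-trimethyl-1,3-dioxolan-4-yl]propan-1-ol
Conditions: 2,2-dimethoxypropane, CSA (cat.), CH2Cl2, rt; aq NaHCO3
Reagents that add atoms: 2,2-dimethoxypropane, COC(C)(C)OC
Why: Acid-catalysed transketalisation under thermodynamic control prefers the five-membered dioxolane on the vicinal diol over a seven-membered ketal that would involve the primary hydroxyl, which stays free.

Step 5
Reactants: 5 3-[(4R,5S)-2,2,5-trimethyl-1,3-dioxolan-4-yl]propan-1-ol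
Product: 6 3-[(4R,5S)-2,2,5-trimethyl-1,3-dioxolan-4-yl]propanal
Conditions: TEMPO (10 mol %), PhI(OAc)2, CH2Cl2, rt
Reagents that add atoms: none
Why: Oxoammonium (TEMPO) oxidation of a primary alcohol stops at the aldehyde and is mild enough for the acetonide.

Step 6
Reactants: 6 3-[(4R,5S)-2,2,5-trimethyl-1,3-dioxolan-4-yl]propanal; 7 allyl 4-methoxybenzyl ether
Product: 9 (3R,4R)-3-(4-methoxybenzyloxy)-6-[(4R,5S)-2,2,5-trimethyl-1,3-dioxolan-4-yl]hex-1-en-4-ol, via (Z)-alkoxyallylborane 8 (not isolated)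
Conditions: 7, s-BuLi, THF, −78 °C; (−)-Ipc2BOMe [from (+)-α-pinene]; BF3·OEt2; 6, −78 °C → rt; 3 M NaOH, 30% H2O2
Reagents that add atoms: none
Why: Brown γ-alkoxyallylboration, in which the Z-allylborane reacts through a closed chair transition state to give the syn (threo) C6/C7 pair and the (+)-α-pinene-derived ligands direct attack to the Si face of the aldehyde, so that C7 becomes R and O6 arrives already protected and differentiated from O7.

Step 7
Reactants: 9 (3R,4R)-3-(4-methoxybenzyloxy)-6-[(4R,5S)-2,2,5-trimethyl-1,3-dioxolan-4-yl]hex-1-en-4-ol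
Product: 10 (3R,4R)-3-(4-methoxybenzyloxy)-4-(triethylsilyloxy)-6-[(4R,5S)-2,2,5-trimethyl-1,3-dioxolan-4-yl]hex-1-ene
Conditions: Et3SiCl, imidazole, DMAP (cat.), CH2Cl2, 0 °C → rt
Reagents that add atoms: chlorotriethylsilane, CC[Si](Cl)(CC)CC
Why: Routine silylation masks O7 so that only O5 can be acylated later, and the triethylsilyl group is chosen because it falls together with the acetonide in step 12.

Step 8
Reactants: 10 (3R,4R)-3-(4-methoxybenzyloxy)-4-(triethylsilyloxy)-6-[(4R,5S)-2,2,5-trimethyl-1,3-dioxolan-4-yl]hex-1-ene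
Product: 11 (2S,3R)-2-(4-methoxybenzyloxy)-3-(triethylsilyloxy)-5-[(4R,5S)-2,2,5-trimethyl-1,3-dioxolan-4-yl]pentanal
Conditions: OsO4 (2 mol %), NaIO4, 2,6-lutidine, 1,4-dioxane/H2O (3:1), rt
Reagents that add atoms: sodium periodate, [Na+].[O-]I(=O)(=O)=O (terminal source of the aldehyde oxygen, relayed by OsO4, O=[Os](=O)(=O)=O)
Why: Lemieux–Johnson cleavage of the only alkene, buffered with lutidine, spares the electron-rich PMB ring that ozone would attack and should not epimerise the α-alkoxy aldehyde, which is used without delay.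

Step 9
Reactants: 11 (2S,3R)-2-(4-methoxybenzyloxy)-3-(triethylsilyloxy)-5-[(4R,5S)-2,2,5-trimethyl-1,3-dioxolan-4-yl]pentanal; 12 allylmagnesium bromide
Product: 14 (4R,5R,6R)-5-(4-methoxybenzyloxy)-6-(triethylsilyloxy)-8-[(4R,5S)-2,2,5-trimethyl-1,3-dioxolan-4-yl]oct-1-en-4-ol, via B-allyldiisopinocampheylborane 13 (not isolated)
Conditions: 12, (+)-Ipc2BOMe [from (−)-α-pinene], Et2O, 0 °C → rt; 11, −78 °C; 3 M NaOH, 30% H2O2
Reagents that add atoms: none
Why: Brown allylboration, in which the (−)-α-pinene-derived reagent adds to the Re face of the aldehyde to set 5R, the 5,6-anti relationship that the Felkin–Anh bias of the α-alkoxy aldehyde also favours (matched pair).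

Step 10
Reactants: 14 (4R,5R,6R)-5-(4-methoxybenzyloxy)-6-(triethylsilyloxy)-8-[(4R,5S)-2,2,5-trimethyl-1,3-dioxolan-4-yl]oct-1-en-4-ol; 15 acryloyl chloride
Product: 16 (4R,5R,6R)-5-(4-methoxybenzyloxy)-6-(triethylsilyloxy)-8-[(4R,5S)-2,2,5-trimethyl-1,3-dioxolan-4-yl]oct-1-en-4-yl acrylate
Conditions: 15, Et3N, DMAP (cat.), CH2Cl2, 0 °C
Reagents that add atoms: none
Why: O-Acylation of the only free hydroxyl (O5) proceeds with retention because the C5–O bond is not involved.

Step 11
Reactants: 16 (4R,5R,6R)-5-(4-methoxybenzyloxy)-6-(triethylsilyloxy)-8-[(4R,5S)-2,2,5-trimethyl-1,3-dioxolan-4-yl]oct-1-en-4-yl acrylate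
Product: 17 (6R)-6-{(1R,2R)-1-(4-methoxybenzyloxy)-2-(triethylsilyloxy)-4-[(4R,5S)-2,2,5-trimethyl-1,3-dioxolan-4-yl]butyl}-5,6-dihydro-2H-pyran-2-one
Conditions: second-generation Grubbs catalyst (H2IMes)(PCy3)Cl2Ru=CHPh (5 mol %), CH2Cl2 (high dilution), reflux
Reagents that add atoms: none
Why: Ring-closing metathesis of a homoallylic acrylate is the standard entry to 5,6-dihydropyran-2-ones, and the six-membered ring enforces the Z C2=C3 bond.

Step 12
Reactants: 17 (6R)-6-{(1R,2R)-1-(4-methoxybenzyloxy)-2-(triethylsilyloxy)-4-[(4R,5S)-2,2,5-trimethyl-1,3-dioxolan-4-yl]butyl}-5,6-dihydro-2H-pyran-2-one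
Product: 18 (6R)-6-[(1S,2R,5R,6S)-2,5,6-trihydroxy-1-(4-methoxybenzyloxy)heptyl]-5,6-dihydro-2H-pyran-2-one
Conditions: 2 M aq HCl/THF (1:3), rt
Reagents that add atoms: none
Why: Dilute aqueous acid hydrolyses ketal and triethylsilyl ether together but leaves the PMB ether and lactone, and the 5,7-anti arrangement should disfavour oxa-Michael addition of O7 to C3 because the bridged bicycle would have to carry the C8 chain axially under the lactone bridge.

Step 13
Reactants: 19 caffeic acid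
Product: 21 (E)-3-[3,4-bis(tert-butyldimethylsilyloxy)phenyl]acrylic acid, via tris-silyl caffeate 20 (not isolated)
Conditions: TBSCl (3.5 equiv), imidazole, DMF, rt; then AcOH/THF/H2O (3:1:1), rt
Reagents that add atoms: tert-butyldimethylsilyl chloride, CC(C)(C)[Si](C)(C)Cl
Why: Exhaustive silylation followed by mild acid hydrolysis exploits the far higher lability of a silyl ester compared with aryl silyl ethers, and the E-alkene of the natural acid is carried over unchanged.

Step 14
Reactants: 21 (E)-3-[3,4-bis(tert-butyldimethylsilyloxy)phenyl]acrylic acid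
Product: 22 (E)-3-[3,4-bis(tert-butyldimethylsilyloxy)phenyl]acrylamide
Conditions: EDC·HCl, HOBt, NH4Cl, i-Pr2NEt, DMF, 0 °C → rt
Reagents that add atoms: ammonium chloride, [NH4+].[Cl-]
Why: Carbodiimide/HOBt coupling with ammonia released in situ is a near-neutral amide synthesis that the base-sensitive aryl silyl ethers should tolerate.

Step 15
Reactants: 22 (E)-3-[3,4-bis(tert-butyldimethylsilyloxy)phenyl]acrylamide
Product: 24 trimethyl ortho-(E)-3-[3,4-bis(tert-butyldimethylsilyloxy)phenyl]acrylate, via imidate triflate 23 (not isolated)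
Conditions: MeOTf, CH2Cl2, 0 °C → rt; then dry MeOH/hexane, rt; Et3N, filtration through basic Al2O3
Reagents that add atoms: methyl trifluoromethanesulfonate, COS(=O)(=O)C(F)(F)F; methanol, CO
Why: O-Methylation of the primary amide gives the same imidate salt as a Pinner reaction but without excess HCl or a nucleophilic counter-ion, and Pinner-type methanolysis of that salt should then furnish the orthoester and ammonium triflate while aryl silyl ethers and alkene geometry survive.

Step 16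
Reactants: 18 (6R)-6-[(1S,2R,5R,6S)-2,5,6-trihydroxy-1-(4-methoxybenzyloxy)heptyl]-5,6-dihydro-2H-pyran-2-one; 24 trimethyl ortho-(E)-3-[3,4-bis(tert-butyldimethylsilyloxy)phenyl]acrylate
Product: 27 (1S)-1-[(2S,5R)-5-{(S)-(4-methoxybenzyloxy)[(2R)-6-oxo-3,6-dihydro-2H-pyran-2-yl]methyl}tetrahydrofuran-2-yl]ethyl (E)-3-[3,4-bis(tert-butyldimethylsilyloxy)phenyl]acrylate, via cyclic orthoester 25 (not isolated), via dioxolanylium ion 26 (not isolated)
Conditions: 24 (1.5 equiv), PPTS (5 mol %), CH2Cl2, rt; then BF3·OEt2 (0.2 equiv), −30 → 0 °C; Et3N quench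
Reagents that add atoms: none
Why: Proposed new method: PPTS-catalysed alkoxy exchange binds only the vicinal O10/O11 pair of 18 to the acyl carbon of 24 as the 2-methoxy-1,3-dioxolane 25 (the lone O7 can exchange only reversibly), BF3·OEt2 removes the methoxy group to give the 2-styryl-1,3-dioxolan-2-ylium ion 26, and O7–H displaces O10 from C10 in an intramolecular SN2 reaction that leaves the acyl group as the ester on O11. The closest known reaction type is the orthoacetate-mediated cyclisation of 1,2,5-triols through acetoxonium ions to 2-(1-acyloxyalkyl)tetrahydrofurans; new here is an alkenyl orthoester whose cation is further stabilised by the electron-rich styryl group, which should ease ionisation and slow the substitution without changing its course, because capture at the acyl carbon or at the styryl β-carbon is reversible whereas C–O bond formation at C10 is not. The tetrahydrofuran ring closes in the 5-exo-tet mode. C10 is the only centre that changes: backside attack on the bridged, non-ionising C10–O bond inverts the rhamnose-derived 10R centre to 10S, turning the erythro C10/C11 pair into the threo pair and giving the 2,5-cis ring, while C7 and C11 keep their C–O bonds and configurations. The step needs attack at C10 rather than C11 and O7 as the sole nucleophile; the three-carbon tether favours the five- over the six-membered transition state, O6 is blocked as its PMB ether and O5 is locked in the lactone.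

Step 17
Reactants: 27 (1S)-1-[(2S,5R)-5-{(S)-(4-methoxybenzyloxy)[(2R)-6-oxo-3,6-dihydro-2H-pyran-2-yl]methyl}tetrahydrofuran-2-yl]ethyl (E)-3-[3,4-bis(tert-butyldimethylsilyloxy)phenyl]acrylate
Product: 28 (1S)-1-[(2S,5R)-5-{(S)-hydroxy[(2R)-6-oxo-3,6-dihydro-2H-pyran-2-yl]methyl}tetrahydrofuran-2-yl]ethyl (E)-3-[3,4-bis(tert-butyldimethylsilyloxy)phenyl]acrylate
Conditions: DDQ (1.3 equiv), CH2Cl2/pH 7 phosphate buffer (10:1), 0 °C
Reagents that add atoms: none
Why: Oxidative PMB cleavage needs a benzylic C–H next to an electron-rich ring, which only the PMB ether offers, so charge transfer to the silylated caffeate should be unproductive, and the step precedes desilylation because a free catechol would be oxidised.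

Step 18
Reactants: 28 (1S)-1-[(2S,5R)-5-{(S)-hydroxy[(2R)-6-oxo-3,6-dihydro-2H-pyran-2-yl]methyl}tetrahydrofuran-2-yl]ethyl (E)-3-[3,4-bis(tert-butyldimethylsilyloxy)phenyl]acrylate
Product: 29 (1S)-1-[(2S,5R)-5-{(S)-hydroxy[(2R)-6-oxo-3,6-dihydro-2H-pyran-2-yl]methyl}tetrahydrofuran-2-yl]ethyl (E)-3-(3,4-dihydroxyphenyl)acrylate (CNP0300981.1)
Conditions: HF·pyridine, pyridine, THF, 0 °C → rt, argon
Reagents that add atoms: none
Why: Buffered fluoride cleaves the aryl silyl ethers under slightly acidic conditions, which avoids phenoxide formation, catechol oxidation and base-induced oxa-Michael addition or ester cleavage.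

Compound list
1 | 3,4-di-O-acetyl-L-rhamnal | C[C@@H]1OC=C[C@H](OC(C)=O)[C@H]1OC(C)=O | starting material
2 | (2E,4R,5S)-4-acetoxy-5-hydroxyhex-2-enal | C[C@H](O)[C@H](OC(C)=O)/C=C/C=O | intermediate
3 | 4-O-acetyl-2,3,6-trideoxy-L-erythro-hexopyranose (anomeric mixture) | C[C@@H]1OC(O)CC[C@H]1OC(C)=O | intermediate
4 | (4R,5S)-hexane-1,4,5-triol | C[C@H](O)[C@H](O)CCCO | intermediate
5 | 3-[(4R,5S)-2,2,5-trimethyl-1,3-dioxolan-4-yl]propan-1-ol | C[C@@H]1OC(C)(C)O[C@@H]1CCCO | intermediate
6 | 3-[(4R,5S)-2,2,5-trimethyl-1,3-dioxolan-4-yl]propanal | C[C@@H]1OC(C)(C)O[C@@H]1CCC=O | intermediate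
7 | allyl 4-methoxybenzyl ether | C=CCOCc1ccc(OC)cc1 | starting material
8 | [(Z)-3-(4-methoxybenzyloxy)allyl]diisopinocampheylborane, Ipc groups from (+)-α-pinene (not isolated) | COc1ccc(CO/C=C\CB([C@@H]2C[C@@H]3C[C@H]([C@H]2C)C3(C)C)[C@@H]2C[C@@H]3C[C@H]([C@H]2C)C3(C)C)cc1 | intermediate
9 | (3R,4R)-3-(4-methoxybenzyloxy)-6-[(4R,5S)-2,2,5-trimethyl-1,3-dioxolan-4-yl]hex-1-en-4-ol | C[C@@H]1OC(C)(C)O[C@@H]1CC[C@@H](O)[C@H](OCc2ccc(OC)cc2)C=C | intermediate
10 | (3R,4R)-3-(4-methoxybenzyloxy)-4-(triethylsilyloxy)-6-[(4R,5S)-2,2,5-trimethyl-1,3-dioxolan-4-yl]hex-1-ene | C[C@@H]1OC(C)(C)O[C@@H]1CC[C@@H](O[Si](CC)(CC)CC)[C@H](OCc2ccc(OC)cc2)C=C | intermediate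
11 | (2S,3R)-2-(4-methoxybenzyloxy)-3-(triethylsilyloxy)-5-[(4R,5S)-2,2,5-trimethyl-1,3-dioxolan-4-yl]pentanal | C[C@@H]1OC(C)(C)O[C@@H]1CC[C@@H](O[Si](CC)(CC)CC)[C@H](OCc2ccc(OC)cc2)C=O | intermediate
12 | allylmagnesium bromide | C=CC[Mg]Br | starting material
13 | B-allyldiisopinocampheylborane, Ipc groups from (−)-α-pinene (not isolated) | C=CCB([C@H]1C[C@H]2C[C@@H]([C@@H]1C)C2(C)C)[C@H]1C[C@H]2C[C@@H]([C@@H]1C)C2(C)C | intermediate
14 | (4R,5R,6R)-5-(4-methoxybenzyloxy)-6-(triethylsilyloxy)-8-[(4R,5S)-2,2,5-trimethyl-1,3-dioxolan-4-yl]oct-1-en-4-ol | C[C@@H]1OC(C)(C)O[C@@H]1CC[C@@H](O[Si](CC)(CC)CC)[C@H](OCc2ccc(OC)cc2)[C@H](O)CC=C | intermediate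
15 | acryloyl chloride | C=CC(=O)Cl | starting material
16 | (4R,5R,6R)-5-(4-methoxybenzyloxy)-6-(triethylsilyloxy)-8-[(4R,5S)-2,2,5-trimethyl-1,3-dioxolan-4-yl]oct-1-en-4-yl acrylate | C[C@@H]1OC(C)(C)O[C@@H]1CC[C@@H](O[Si](CC)(CC)CC)[C@H](OCc2ccc(OC)cc2)[C@H](OC(=O)C=C)CC=C | intermediate
17 | (6R)-6-{(1R,2R)-1-(4-methoxybenzyloxy)-2-(triethylsilyloxy)-4-[(4R,5S)-2,2,5-trimethyl-1,3-dioxolan-4-yl]butyl}-5,6-dihydro-2H-pyran-2-one | C[C@@H]1OC(C)(C)O[C@@H]1CC[C@@H](O[Si](CC)(CC)CC)[C@H](OCc2ccc(OC)cc2)[C@H]3CC=CC(=O)O3 | intermediate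
18 | (6R)-6-[(1S,2R,5R,6S)-2,5,6-trihydroxy-1-(4-methoxybenzyloxy)heptyl]-5,6-dihydro-2H-pyran-2-one (5R,6S,7R,10R,11S) | C[C@H](O)[C@H](O)CC[C@@H](O)[C@H](OCc1ccc(OC)cc1)[C@H]2CC=CC(=O)O2 | intermediate
19 | caffeic acid | OC(=O)/C=C/c1ccc(O)c(O)c1 | starting material
20 | tert-butyldimethylsilyl (E)-3-[3,4-bis(tert-butyldimethylsilyloxy)phenyl]acrylate (not isolated) | CC(C)(C)[Si](C)(C)OC(=O)/C=C/c1ccc(O[Si](C)(C)C(C)(C)C)c(O[Si](C)(C)C(C)(C)C)c1 | intermediate
21 | (E)-3-[3,4-bis(tert-butyldimethylsilyloxy)phenyl]acrylic acid | OC(=O)/C=C/c1ccc(O[Si](C)(C)C(C)(C)C)c(O[Si](C)(C)C(C)(C)C)c1 | intermediate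
22 | (E)-3-[3,4-bis(tert-butyldimethylsilyloxy)phenyl]acrylamide | NC(=O)/C=C/c1ccc(O[Si](C)(C)C(C)(C)C)c(O[Si](C)(C)C(C)(C)C)c1 | intermediate
23 | methyl (E)-3-[3,4-bis(tert-butyldimethylsilyloxy)phenyl]acrylimidate, triflate salt (not isolated) | COC(=[NH2+])/C=C/c1ccc(O[Si](C)(C)C(C)(C)C)c(O[Si](C)(C)C(C)(C)C)c1.[O-]S(=O)(=O)C(F)(F)F | intermediate
24 | trimethyl ortho-(E)-3-[3,4-bis(tert-butyldimethylsilyloxy)phenyl]acrylate | COC(OC)(OC)/C=C/c1ccc(O[Si](C)(C)C(C)(C)C)c(O[Si](C)(C)C(C)(C)C)c1 | intermediate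
25 | O10,O11-cyclic methyl orthoester of 18 (2-methoxy-2-styryl-1,3-dioxolane, epimers at the ortho carbon; 5R,6S,7R,10R,11S; not isolated) | C[C@@H]1OC(OC)(/C=C/c2ccc(O[Si](C)(C)C(C)(C)C)c(O[Si](C)(C)C(C)(C)C)c2)O[C@@H]1CC[C@@H](O)[C@H](OCc3ccc(OC)cc3)[C@H]4CC=CC(=O)O4 | intermediate
26 | 2-styryl-1,3-dioxolan-2-ylium ion bridging O10 and O11, methoxytrifluoroborate salt (not isolated) | C[C@@H]1OC(/C=C/c2ccc(O[Si](C)(C)C(C)(C)C)c(O[Si](C)(C)C(C)(C)C)c2)=[O+][C@@H]1CC[C@@H](O)[C@H](OCc3ccc(OC)cc3)[C@H]4CC=CC(=O)O4.CO[B-](F)(F)F | intermediate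
27 | target as C6 PMB ether and catechol bis-TBS ether (5R,6S,7R,10S,11S) | C[C@H](OC(=O)/C=C/c1ccc(O[Si](C)(C)C(C)(C)C)c(O[Si](C)(C)C(C)(C)C)c1)[C@@H]2CC[C@H]([C@H](OCc3ccc(OC)cc3)[C@H]4CC=CC(=O)O4)O2 | intermediate
28 | target as catechol bis-TBS ether (5R,6S,7R,10S,11S) | C[C@H](OC(=O)/C=C/c1ccc(O[Si](C)(C)C(C)(C)C)c(O[Si](C)(C)C(C)(C)C)c1)[C@@H]2CC[C@H]([C@H](O)[C@H]3CC=CC(=O)O3)O2 | intermediate
29 | CNP0300981.1 (5R,6S,7R,10S,11S) | C[C@H](OC(=O)/C=C/c1ccc(O)c(O)c1)[C@@H]1CC[C@H]([C@H](O)[C@H]2CC=CC(=O)O2)O1 | target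

Total step count: 18. Longest linear sequence: 15 (steps 1–12 and 16–18); steps 13–15 form the three-step orthoester branch.

Steps most likely to fail

1. Step 16. The styryl-stabilised cation may be too weak an electrophile at C10. Reversible capture at the acyl carbon would then prevail and work-up would only hydrolyse the orthoester, while longer exposure to the Lewis acid could cost the PMB ether. The fallback sets out from 18 and uses the established acetoxonium version. Trimethyl orthoacetate/PPTS followed by BF3·OEt2 in CH2Cl2 would close the same ring with the same inversion and give (1S)-1-[(2S,5R)-5-{(S)-(4-methoxybenzyloxy)[(2R)-6-oxo-3,6-dihydro-2H-pyran-2-yl]methyl}tetrahydrofuran-2-yl]ethyl acetate F1. Brief K2CO3/MeOH at 0 °C would free the C11 carbinol (6R)-6-{(S)-[(2R,5S)-5-[(1S)-1-hydroxyethyl]tetrahydrofuran-2-yl](4-methoxybenzyloxy)methyl}-5,6-dihydro-2H-pyran-2-one F2, in which no hydroxyl is placed for oxa-Michael addition. Steglich esterification with acid 21 (EDC·HCl, DMAP, CH2Cl2), which retains C11, comes back to the route at 27.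

2. Step 15. Methanolysis of the conjugated, donor-stabilised imidate salt may be sluggish, dealkylation back to the amide may compete, and the very acid-labile acyclic orthoester may hydrolyse during isolation. The fallback sets out from 22 and avoids the acyclic orthoester altogether. The amide is O-methylated as before, and the CH2Cl2 solution of imidate triflate 23 is added directly to triol 18 over 4 Å molecular sieves. After the first alcoholysis the second C–O bond forms intramolecularly and ammonium triflate precipitates. The sequence returns at cyclic orthoester 25, which is ionised with BF3·OEt2 as in step 16. This detour makes no compound outside the list (F0).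

3. Step 6. Metalation of the allyl PMB ether may be accompanied by benzylic deprotonation and Wittig rearrangement, which would lower conversion, and erosion of the Z-geometry would lower syn selectivity. The fallback sets out from 6 and replaces allylboration by an Evans syn glycolate aldol.
   - (S)-4-Benzyl-3-[(4-methoxybenzyloxy)acetyl]oxazolidin-2-one F3 is made by N-acylation of lithiated (S)-4-benzyloxazolidin-2-one with the pivalic mixed anhydride of (4-methoxybenzyloxy)acetic acid.
   - F3 is enolised with Bu2BOTf/Et3N and added to 6 to give (S)-4-benzyl-3-{(2S,3R)-3-hydroxy-2-(4-methoxybenzyloxy)-5-[(4R,5S)-2,2,5-trimethyl-1,3-dioxolan-4-yl]pentanoyl}oxazolidin-2-one F4.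
   - Silylation (Et3SiCl, imidazole) gives its 3-O-triethylsilyl ether F5.
   - LiBH4 (Et2O, MeOH) removes the auxiliary to give (2R,3R)-2-(4-methoxybenzyloxy)-3-(triethylsilyloxy)-5-[(4R,5S)-2,2,5-trimethyl-1,3-dioxolan-4-yl]pentan-1-ol F6.
   - Dess–Martin oxidation comes back to the route at 11, bypassing steps 6–8.

Further compounds
F1 | step 16 | (1S)-1-[(2S,5R)-5-{(S)-(4-methoxybenzyloxy)[(2R)-6-oxo-3,6-dihydro-2H-pyran-2-yl]methyl}tetrahydrofuran-2-yl]ethyl acetate | C[C@H](OC(C)=O)[C@@H]1CC[C@H]([C@H](OCc2ccc(OC)cc2)[C@H]3CC=CC(=O)O3)O1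
F2 | step 16 | (6R)-6-{(S)-[(2R,5S)-5-[(1S)-1-hydroxyethyl]tetrahydrofuran-2-yl](4-methoxybenzyloxy)methyl}-5,6-dihydro-2H-pyran-2-one | C[C@H](O)[C@@H]1CC[C@H]([C@H](OCc2ccc(OC)cc2)[C@H]3CC=CC(=O)O3)O1
F0 | step 15 | none | none
F3 | step 6 | (S)-4-benzyl-3-[(4-methoxybenzyloxy)acetyl]oxazolidin-2-one | COc1ccc(COCC(=O)N2[C@@H](Cc3ccccc3)COC2=O)cc1
F4 | step 6 | (S)-4-benzyl-3-{(2S,3R)-3-hydroxy-2-(4-methoxybenzyloxy)-5-[(4R,5S)-2,2,5-trimethyl-1,3-dioxolan-4-yl]pentanoyl}oxazolidin-2-one | C[C@@H]1OC(C)(C)O[C@@H]1CC[C@@H](O)[C@H](OCc2ccc(OC)cc2)C(=O)N3[C@@H](Cc4ccccc4)COC3=O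
F5 | step 6 | (S)-4-benzyl-3-{(2S,3R)-2-(4-methoxybenzyloxy)-3-(triethylsilyloxy)-5-[(4R,5S)-2,2,5-trimethyl-1,3-dioxolan-4-yl]pentanoyl}oxazolidin-2-one | C[C@@H]1OC(C)(C)O[C@@H]1CC[C@@H](O[Si](CC)(CC)CC)[C@H](OCc2ccc(OC)cc2)C(=O)N3[C@@H](Cc4ccccc4)COC3=O
F6 | step 6 | (2R,3R)-2-(4-methoxybenzyloxy)-3-(triethylsilyloxy)-5-[(4R,5S)-2,2,5-trimethyl-1,3-dioxolan-4-yl]pentan-1-ol | C[C@@H]1OC(C)(C)O[C@@H]1CC[C@@H](O[Si](CC)(CC)CC)[C@H](OCc2ccc(OC)cc2)CO
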